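Everything rests on building ring A of unit 2, the naringenin half, from open-chain pieces so that its three oxygens arrive already differentiated. One thermal benzannulation of 3-ethoxycyclobutenone with a triisopropylsiloxyalkyne forms C8–C8a and C6–C7, re-forms C4a–C8a and delivers a phenol with O1 free, O5 as ethyl ether, O7 as silyl ether, the two-carbon arm for C3 and C4 of unit 1 on C8, and C4a unsubstituted. The alkyne is the silylated ynolate of ethyl 3,3-diethoxypropanoate. Protected O1 then directs acylation to C4a, the arm becomes a deoxybenzoin, and C2 of each unit is set late under catalyst control.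

Key step: step 2

Remarks on the chemistry:
- Unit 1 is the flavanone joined through C3 (3,4-dihydroxyphenyl at C2; target 2R,3S, trans). Unit 2 is the flavanone joined through C8 (4-hydroxyphenyl at C2; target 2S).
- The alkyne that fits the ring-forming step has four chain carbons, 4,4-diethoxy-1-(triisopropylsilyloxy)but-1-yne. One-carbon homologation of the three-carbon ester gives exactly this; a five-carbon alkyne would place an extra CH2 between C8 of unit 2 and C3 of unit 1.
- Assumption: the tribenzyl ether of phloroglucinol, 4-(benzyloxy)phenylboronic acid, 3,4-bis(benzyloxy)benzaldehyde and both antipodes of t-BuPyOx are bought. The ligand antipode for 2S is assigned by analogy with simple chromones and is to be confirmed on the first run.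

Step 1
Reactants: 1 ethyl 3,3-diethoxypropanoate
Product: 3 4,4-diethoxy-1-(triisopropylsilyloxy)but-1-yne, via lithium ynolate 2 (not isolated)
Conditions: CH2Br2, LiTMP (lithium 2,2,6,6-tetramethylpiperidide), THF, −78 °C, then 1; n-BuLi, −78 → 0 °C; TIPSOTf, −78 → 0 °C
Reagents that add atoms: dibromomethane, BrCBr; triisopropylsilyl trifluoromethanesulfonate, CC(C)[Si](OS(=O)(=O)C(F)(F)F)(C(C)C)C(C)C
Why: Kowalski ester homologation, in which LiCHBr2 adds to the ester, the dibromo ketone enolate undergoes Br/Li exchange and 1,2-shift to ynolate 2, and O-silylation with the hindered silyl triflate gives the isolable ynol silyl ether; the acetal is inert to base and sits too far from the carbanionic carbon for β-elimination, and adding the ester to preformed LiCHBr2 limits ester enolisation.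

Step 2
Reactants: 3 4,4-diethoxy-1-(triisopropylsilyloxy)but-1-yne; 4 3-ethoxycyclobut-2-en-1-one
Product: 9 2-(2,2-diethoxyethyl)-5-ethoxy-3-(triisopropylsilyloxy)phenol, via vinylketene 5 (not isolated), via vinylcyclobutenone 6 (not isolated), via dienylketene 7 (not isolated), via cyclohexadienone 8 (not isolated)
Conditions: toluene, 80 → 110 °C, sealed tube, 3 in slight excess
Reagents that add atoms: none
Why: Four-electron electrocyclic opening of 4 gives the (1-ethoxyvinyl)ketene 5, which adds [2+2] to the electron-rich alkyne 3 to give cyclobutenone 6; this opens to dienylketene 7, which closes ring A of unit 2 by a thermal six-electron disrotatory electrocyclisation to dienone 8 and tautomerises to phenol 9. The closest known reaction type is the Danheiser benzannulation of 3-substituted cyclobutenones with triisopropylsiloxyalkynes to 2-alkylresorcinol monosilyl ethers; the 3-ethoxy group rides along and turns the resorcinol pattern into a phloroglucinol pattern, which is the extension and the main risk. No stereocentre is formed. The step needs one regiochemistry in the [2+2] event: the alkyl-bearing alkyne carbon, made nucleophilic by the ynol ether oxygen, must bond to the ketene carbonyl carbon, so that the arm lands between the free phenol (O1) and the silyl ether (O7) with the ethoxy group (O5) para to it. C4a, ortho to the free phenol, stays unsubstituted.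

Step 3
Reactants: 9 2-(2,2-diethoxyethyl)-5-ethoxy-3-(triisopropylsilyloxy)phenol
Product: 10 2-(2,2-diethoxyethyl)-5-ethoxy-1-(methoxymethoxy)-3-(triisopropylsilyloxy)benzene
Conditions: MOMCl, iPr2NEt, CH2Cl2, 0 °C → rt
Reagents that add atoms: chloromethyl methyl ether, COCCl
Why: O-alkylation of the only free phenol (MOM protection); the ether keeps O1 from closing onto the acetal carbon (benzofuran formation) and is the directing group for the next step.

Step 4
Reactants: 10 2-(2,2-diethoxyethyl)-5-ethoxy-1-(methoxymethoxy)-3-(triisopropylsilyloxy)benzene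
Product: 12 1-[3-(2,2-diethoxyethyl)-6-ethoxy-2-(methoxymethoxy)-4-(triisopropylsilyloxy)phenyl]ethan-1-one, via aryllithium 11 (not isolated)
Conditions: n-BuLi, THF, 0 °C; then MeC(O)N(OMe)Me, −78 °C → rt
Reagents that add atoms: N-methoxy-N-methylacetamide, CC(=O)N(C)OC
Why: Directed ortho-metalation, since C4a–H is the only ring position flanked by two coordinating alkoxy groups (OMOM and OEt) while C6–H lies next to the bulky, non-coordinating silyl ether; the Weinreb amide gives a stable chelate and so the ketone without over-addition.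

Step 5
Reactants: 12 1-[3-(2,2-diethoxyethyl)-6-ethoxy-2-(methoxymethoxy)-4-(triisopropylsilyloxy)phenyl]ethan-1-one
Product: 13 (E)-1-[3-(2,2-diethoxyethyl)-6-ethoxy-2-(methoxymethoxy)-4-(triisopropylsilyloxy)phenyl]-3-(dimethylamino)prop-2-en-1-one
Conditions: Me2NCH(OMe)2 (neat), 100 °C
Reagents that add atoms: N,N-dimethylformamide dimethyl acetal, COC(OC)N(C)C
Why: Condensation of the methyl ketone with the amide acetal gives the enaminone, the standard one-carbon extension toward a chromone; the medium is acid-free, so both acetals and the silyl ether persist.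

Step 6
Reactants: 13 (E)-1-[3-(2,2-diethoxyethyl)-6-ethoxy-2-(methoxymethoxy)-4-(triisopropylsilyloxy)phenyl]-3-(dimethylamino)prop-2-en-1-one
Product: 15 2-[5-ethoxy-4-oxo-7-(triisopropylsilyloxy)-4H-chromen-8-yl]acetaldehyde, via chromone acetal 14 (not isolated)
Conditions: HCl (1.25 M in EtOH), rt; then 2 M aq. HCl, THF, rt
Reagents that add atoms: water, O
Why: Acidic ethanolysis removes the MOM group and the freed O1 adds to the protonated enaminone and expels dimethylamine (addition–elimination) to give the chromone, while the side-chain acetal only exchanges with ethanol; water is added after O1 is locked in the pyranone, so acetal hydrolysis to the aldehyde cannot lead on to a benzofuran.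

Step 7
Reactants: 15 2-[5-ethoxy-4-oxo-7-(triisopropylsilyloxy)-4H-chromen-8-yl]acetaldehyde
Product: 16 2-[5-ethoxy-4-oxo-7-(triisopropylsilyloxy)-4H-chromen-8-yl]acetic acid
Conditions: NaClO2, NaH2PO4, 2-methylbut-2-ene, t-BuOH/H2O, 0 °C → rt
Reagents that add atoms: sodium chlorite, [Na+].[O-]Cl=O
Why: Pinnick oxidation converts the enolisable arylacetaldehyde to the acid under buffered conditions, the alkene scavenging HOCl so that the ring and the silyl ether are left alone.

Step 8
Reactants: 16 2-[5-ethoxy-4-oxo-7-(triisopropylsilyloxy)-4H-chromen-8-yl]acetic acid; 17 1,3,5-tris(benzyloxy)benzene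
Product: 19 5-ethoxy-8-{2-oxo-2-[2,4,6-tris(benzyloxy)phenyl]ethyl}-7-(triisopropylsilyloxy)-4H-chromen-4-one, via mixed anhydride 18 (not isolated)
Conditions: TFAA (1.1 equiv), CH2Cl2, 0 °C; then 17, 0 °C → rt
Reagents that add atoms: none
Why: Friedel–Crafts acylation through the mixed trifluoroacetic anhydride, for which the phloroglucinol triether is nucleophilic enough without a metal Lewis acid; its three ring positions are equivalent, the product is deactivated toward a second acylation, and ring A of unit 2 is deactivated by the pyranone carbonyl.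

Step 9
Reactants: 19 5-ethoxy-8-{2-oxo-2-[2,4,6-tris(benzyloxy)phenyl]ethyl}-7-(triisopropylsilyloxy)-4H-chromen-4-one; 20 4-(benzyloxy)phenylboronic acid
Product: 21 (2S)-2-[4-(benzyloxy)phenyl]-5-ethoxy-8-{2-oxo-2-[2,4,6-tris(benzyloxy)phenyl]ethyl}-7-(triisopropylsilyloxy)chroman-4-one
Conditions: Pd(OCOCF3)2 (10 mol %), (R)-t-BuPyOx [(R)-4-tert-butyl-2-(pyridin-2-yl)-4,5-dihydrooxazole] (12 mol %), NH4PF6 (30 mol %), H2O (5 equiv), ClCH2CH2Cl, 60 °C
Reagents that add atoms: none
Why: Palladium-catalysed asymmetric conjugate addition of an arylboronic acid to a chromone (aryl transfer from boron, enantio-determining insertion of C2=C3 into the aryl–palladium bond, protonolysis), a known reaction of chromones; the ligand antipode is chosen to deliver the aryl group to the face that gives C2 (S) of unit 2, and the base-free medium should leave the new flavanone configurationally stable.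

Step 10
Reactants: 21 (2S)-2-[4-(benzyloxy)phenyl]-5-ethoxy-8-{2-oxo-2-[2,4,6-tris(benzyloxy)phenyl]ethyl}-7-(triisopropylsilyloxy)chroman-4-one
Product: 22 (2S)-2-[4-(benzyloxy)phenyl]-8-{2-[2,4-bis(benzyloxy)-6-hydroxyphenyl]-2-oxoethyl}-5-ethoxy-7-(triisopropylsilyloxy)chroman-4-one
Conditions: BCl3 (2.1 equiv, one per carbonyl group), CH2Cl2, −78 °C; MeOH quench at −78 °C
Reagents that add atoms: none
Why: Chelation-controlled ether cleavage, in which BCl3 bound to the ketone oxygen removes one ortho benzyl group of ring A of unit 1 at −78 °C; the chelated ethyl ether of unit 2 needs a higher temperature, and the remote benzyl ethers lack the chelate and meet no free BCl3.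

Step 11
Reactants: 22 (2S)-2-[4-(benzyloxy)phenyl]-8-{2-[2,4-bis(benzyloxy)-6-hydroxyphenyl]-2-oxoethyl}-5-ethoxy-7-(triisopropylsilyloxy)chroman-4-one; 23 3,4-bis(benzyloxy)benzaldehyde
Product: 25 (2R,3S)-5,7-bis(benzyloxy)-2-[3,4-bis(benzyloxy)phenyl]-3-{(2S)-2-[4-(benzyloxy)phenyl]-5-ethoxy-4-oxo-7-(triisopropylsilyloxy)chroman-8-yl}chroman-4-one, via chalcone 24 (not isolated)
Conditions: 23 (1.1 equiv), 9-amino-9-deoxy-epi-quinidine (20 mol %), PhCO2H (20 mol %), 4 Å molecular sieves, toluene, 40 °C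
Reagents that add atoms: none
Why: Proposed new method: the primary amine of the cinchona catalyst should condense with 23 to an iminium ion that the enol of the hydrogen-bonded ketone 22 attacks (Mannich-type), loss of the amine then gives the α-aryl-2′-hydroxychalcone 24, and the quinuclidine of the same catalyst, ion-paired with the phenoxide while the ammonium group binds the carbonyl oxygen, should guide the 6-endo oxa-Michael closure to one enone face and set C2 (R); C3 then settles as S by enolisation to the favoured trans-diequatorial isomer; the closest known reaction types are the amine-catalysed Knoevenagel condensation/oxa-Michael closure of 2′-hydroxydeoxybenzoins with aryl aldehydes to racemic trans-3-arylflavanones and the cinchona-base-catalysed enantioselective cyclisation of 2′-hydroxychalcones; the facial sense is catalyst-controlled (the epi-quinine pseudo-enantiomer is the alternative), and any 2S,3R material is a diastereomer of 25 that chromatography should remove.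

Step 12
Reactants: 25 (2R,3S)-5,7-bis(benzyloxy)-2-[3,4-bis(benzyloxy)phenyl]-3-{(2S)-2-[4-(benzyloxy)phenyl]-5-ethoxy-4-oxo-7-(triisopropylsilyloxy)chroman-8-yl}chroman-4-one
Product: 26 (2R,3S)-5,7-bis(benzyloxy)-2-[3,4-bis(benzyloxy)phenyl]-3-{(2S)-2-[4-(benzyloxy)phenyl]-5-ethoxy-7-hydroxy-4-oxochroman-8-yl}chroman-4-one
Conditions: HF·pyridine, THF, 0 °C → rt
Reagents that add atoms: none
Why: Fluoride cleavage of the aryl silyl ether under acidic conditions, which avoid the basic media that open flavanone rings and scramble C2.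

Step 13
Reactants: 26 (2R,3S)-5,7-bis(benzyloxy)-2-[3,4-bis(benzyloxy)phenyl]-3-{(2S)-2-[4-(benzyloxy)phenyl]-5-ethoxy-7-hydroxy-4-oxochroman-8-yl}chroman-4-one
Product: 27 (2R,3S)-2-(3,4-dihydroxyphenyl)-5,7-dihydroxy-3-[(2S)-5,7-dihydroxy-2-(4-hydroxyphenyl)-4-oxochroman-8-yl]chroman-4-one
Conditions: BCl3 (excess), C6HMe5, CH2Cl2, −78 °C → rt; MeOH
Reagents that add atoms: none
Why: Lewis-acid dealkylation, in which BCl3 with pentamethylbenzene as cation scavenger cleaves the five benzyl ethers at low temperature and, on warming, the ethyl ether held in a boron chelate with the unit 2 carbonyl; neither base nor hydrogen is used, so the three stereocentres and the benzylic C2–O bonds should survive.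

Compound list
1 | ethyl 3,3-diethoxypropanoate | CCOC(=O)CC(OCC)OCC | starting material
2 | lithium 4,4-diethoxybut-1-yn-1-olate | [Li+].[O-]C#CCC(OCC)OCC | intermediate (not isolated)
3 | 4,4-diethoxy-1-(triisopropylsilyloxy)but-1-yne | CCOC(OCC)CC#CO[Si](C(C)C)(C(C)C)C(C)C | intermediate
4 | 3-ethoxycyclobut-2-en-1-one | CCOC1=CC(=O)C1 | starting material
5 | 3-ethoxybuta-1,3-dien-1-one, the (1-ethoxyvinyl)ketene | CCOC(=C)C=C=O | intermediate (not isolated)
6 | 2-(2,2-diethoxyethyl)-4-(1-ethoxyvinyl)-3-(triisopropylsilyloxy)cyclobut-2-en-1-one (racemic) | CCOC(OCC)CC1=C(O[Si](C(C)C)(C(C)C)C(C)C)C(C(=C)OCC)C1=O | intermediate (not isolated)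
7 | 2-(2,2-diethoxyethyl)-5-ethoxy-3-(triisopropylsilyloxy)hexa-1,3,5-trien-1-one (ketene and ethoxyvinyl groups cis) | CCOC(OCC)CC(=C=O)/C(O[Si](C(C)C)(C(C)C)C(C)C)=C\C(=C)OCC | intermediate (not isolated)
8 | 2-(2,2-diethoxyethyl)-5-ethoxy-3-(triisopropylsilyloxy)cyclohexa-2,4-dien-1-one | CCOC(OCC)CC1=C(O[Si](C(C)C)(C(C)C)C(C)C)C=C(OCC)CC1=O | intermediate (not isolated)
9 | 2-(2,2-diethoxyethyl)-5-ethoxy-3-(triisopropylsilyloxy)phenol | CCOC(OCC)Cc1c(O)cc(OCC)cc1O[Si](C(C)C)(C(C)C)C(C)C | intermediate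
10 | 2-(2,2-diethoxyethyl)-5-ethoxy-1-(methoxymethoxy)-3-(triisopropylsilyloxy)benzene | CCOC(OCC)Cc1c(OCOC)cc(OCC)cc1O[Si](C(C)C)(C(C)C)C(C)C | intermediate
11 | [3-(2,2-diethoxyethyl)-6-ethoxy-2-(methoxymethoxy)-4-(triisopropylsilyloxy)phenyl]lithium | CCOC(OCC)Cc1c(OCOC)c([Li])c(OCC)cc1O[Si](C(C)C)(C(C)C)C(C)C | intermediate (not isolated)
12 | 1-[3-(2,2-diethoxyethyl)-6-ethoxy-2-(methoxymethoxy)-4-(triisopropylsilyloxy)phenyl]ethan-1-one | CCOC(OCC)Cc1c(OCOC)c(C(C)=O)c(OCC)cc1O[Si](C(C)C)(C(C)C)C(C)C | intermediate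
13 | (E)-1-[3-(2,2-diethoxyethyl)-6-ethoxy-2-(methoxymethoxy)-4-(triisopropylsilyloxy)phenyl]-3-(dimethylamino)prop-2-en-1-one | CCOC(OCC)Cc1c(OCOC)c(C(=O)/C=C/N(C)C)c(OCC)cc1O[Si](C(C)C)(C(C)C)C(C)C | intermediate
14 | 8-(2,2-diethoxyethyl)-5-ethoxy-7-(triisopropylsilyloxy)-4H-chromen-4-one | CCOC(OCC)Cc1c(O[Si](C(C)C)(C(C)C)C(C)C)cc(OCC)c2c(=O)ccoc12 | intermediate (not isolated)
15 | 2-[5-ethoxy-4-oxo-7-(triisopropylsilyloxy)-4H-chromen-8-yl]acetaldehyde | O=CCc1c(O[Si](C(C)C)(C(C)C)C(C)C)cc(OCC)c2c(=O)ccoc12 | intermediate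
16 | 2-[5-ethoxy-4-oxo-7-(triisopropylsilyloxy)-4H-chromen-8-yl]acetic acid | OC(=O)Cc1c(O[Si](C(C)C)(C(C)C)C(C)C)cc(OCC)c2c(=O)ccoc12 | intermediate
17 | 1,3,5-tris(benzyloxy)benzene | c1ccc(COc2cc(OCc3ccccc3)cc(OCc3ccccc3)c2)cc1 | starting material
18 | 2-[5-ethoxy-4-oxo-7-(triisopropylsilyloxy)-4H-chromen-8-yl]acetic trifluoroacetic anhydride | FC(F)(F)C(=O)OC(=O)Cc1c(O[Si](C(C)C)(C(C)C)C(C)C)cc(OCC)c2c(=O)ccoc12 | intermediate (not isolated)
19 | 5-ethoxy-8-{2-oxo-2-[2,4,6-tris(benzyloxy)phenyl]ethyl}-7-(triisopropylsilyloxy)-4H-chromen-4-one | O=C(Cc1c(O[Si](C(C)C)(C(C)C)C(C)C)cc(OCC)c2c(=O)ccoc12)c1c(OCc2ccccc2)cc(OCc2ccccc2)cc1OCc1ccccc1 | intermediate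
20 | 4-(benzyloxy)phenylboronic acid | OB(O)c1ccc(OCc2ccccc2)cc1 | starting material
21 | (2S)-2-[4-(benzyloxy)phenyl]-5-ethoxy-8-{2-oxo-2-[2,4,6-tris(benzyloxy)phenyl]ethyl}-7-(triisopropylsilyloxy)chroman-4-one | O=C1C[C@@H](c2ccc(OCc3ccccc3)cc2)Oc2c1c(OCC)cc(O[Si](C(C)C)(C(C)C)C(C)C)c2CC(=O)c1c(OCc2ccccc2)cc(OCc2ccccc2)cc1OCc1ccccc1 | intermediate
22 | (2S)-2-[4-(benzyloxy)phenyl]-8-{2-[2,4-bis(benzyloxy)-6-hydroxyphenyl]-2-oxoethyl}-5-ethoxy-7-(triisopropylsilyloxy)chroman-4-one | O=C1C[C@@H](c2ccc(OCc3ccccc3)cc2)Oc2c1c(OCC)cc(O[Si](C(C)C)(C(C)C)C(C)C)c2CC(=O)c1c(O)cc(OCc2ccccc2)cc1OCc1ccccc1 | intermediate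
23 | 3,4-bis(benzyloxy)benzaldehyde | O=Cc1ccc(OCc2ccccc2)c(OCc2ccccc2)c1 | starting material
24 | 1-[2,4-bis(benzyloxy)-6-hydroxyphenyl]-3-[3,4-bis(benzyloxy)phenyl]-2-{(2S)-2-[4-(benzyloxy)phenyl]-5-ethoxy-4-oxo-7-(triisopropylsilyloxy)chroman-8-yl}prop-2-en-1-one (E/Z mixture) | O=C1C[C@@H](c2ccc(OCc3ccccc3)cc2)Oc2c1c(OCC)cc(O[Si](C(C)C)(C(C)C)C(C)C)c2C(=Cc1ccc(OCc2ccccc2)c(OCc2ccccc2)c1)C(=O)c1c(O)cc(OCc2ccccc2)cc1OCc1ccccc1 | intermediate (not isolated)
25 | (2R,3S)-5,7-bis(benzyloxy)-2-[3,4-bis(benzyloxy)phenyl]-3-{(2S)-2-[4-(benzyloxy)phenyl]-5-ethoxy-4-oxo-7-(triisopropylsilyloxy)chroman-8-yl}chroman-4-one | O=C1C[C@@H](c2ccc(OCc3ccccc3)cc2)Oc2c1c(OCC)cc(O[Si](C(C)C)(C(C)C)C(C)C)c2[C@@H]1C(=O)c2c(OCc3ccccc3)cc(OCc3ccccc3)cc2O[C@H]1c1ccc(OCc2ccccc2)c(OCc2ccccc2)c1 | intermediate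
26 | (2R,3S)-5,7-bis(benzyloxy)-2-[3,4-bis(benzyloxy)phenyl]-3-{(2S)-2-[4-(benzyloxy)phenyl]-5-ethoxy-7-hydroxy-4-oxochroman-8-yl}chroman-4-one | O=C1C[C@@H](c2ccc(OCc3ccccc3)cc2)Oc2c1c(OCC)cc(O)c2[C@@H]1C(=O)c2c(OCc3ccccc3)cc(OCc3ccccc3)cc2O[C@H]1c1ccc(OCc2ccccc2)c(OCc2ccccc2)c1 | intermediate
27 | (2R,3S)-2-(3,4-dihydroxyphenyl)-5,7-dihydroxy-3-[(2S)-5,7-dihydroxy-2-(4-hydroxyphenyl)-4-oxochroman-8-yl]chroman-4-one | O=C1C[C@@H](c2ccc(O)cc2)Oc2c1c(O)cc(O)c2[C@@H]1C(=O)c2c(O)cc(O)cc2O[C@H]1c1ccc(O)c(O)c1 | target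

Total step count: 13. Longest linear sequence: 13 steps (1 → 27); 4, 17, 20 and 23 enter as bought partners.

Steps most likely to fail

1. Step 11 (bears the label). The chiral amine may discriminate poorly between the two enone faces in the ring closure, or turn over slowly with the hindered ketone. The aldehyde may also condense at the C3 methylene of unit 2, and the amine may slowly erode C2 of unit 2. The fallback uses known chemistry and changes the order of events so that no amine meets a flavanone. It sets out from 19. Chelation-controlled mono-debenzylation with BCl3 in CH2Cl2 at −78 °C should give 8-{2-[2,4-bis(benzyloxy)-6-hydroxyphenyl]-2-oxoethyl}-5-ethoxy-7-(triisopropylsilyloxy)-4H-chromen-4-one F1 as the hydrogen-bonded phenol. Knoevenagel condensation and oxa-Michael closure of F1 with 23 under piperidinium acetate in toluene at reflux, with an acidic work-up that re-closes any amine-opened chromone, should give under thermodynamic control the trans racemate rac-(2R,3S)-5,7-bis(benzyloxy)-2-[3,4-bis(benzyloxy)phenyl]-3-[5-ethoxy-4-oxo-7-(triisopropylsilyloxy)-4H-chromen-8-yl]chroman-4-one F2 with the chromone of unit 2 still in place. Addition of 20 to F2 under the conditions of step 9 then sets C2 of unit 2 as S under catalyst control and turns the racemate into 25 and its diastereomer (2S,3R)-5,7-bis(benzyloxy)-2-[3,4-bis(benzyloxy)phenyl]-3-{(2S)-2-[4-(benzyloxy)phenyl]-5-ethoxy-4-oxo-7-(triisopropylsilyloxy)chroman-8-yl}chroman-4-one F3 in equal parts. Chromatography removes F3 at the cost of half the material, and the route is rejoined at 25.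

2. Step 2. The donor-substituted cyclobutenone may open too slowly, so that the siloxyalkyne isomerises or the vinylketene dimerises or acylates the product phenol before the cycloaddition. The fallback makes the same vinylketene 5 at room temperature by a photochemical Wolff rearrangement. It sets out from 3. Addition of 1-ethoxyvinyllithium, made from ethyl vinyl ether and t-BuLi, to N-methoxy-N-methylacetamide gives 3-ethoxybut-3-en-2-one F4 as the methyl ketone. Trifluoroacetylation of the kinetic enolate of F4 with LiN(SiMe3)2 and CF3CO2CH2CF3 gives 5-ethoxy-1,1,1-trifluorohex-5-ene-2,4-dione F5 as the activated diketone. Detrifluoroacetylative diazo transfer to F5 with MsN3 and Et3N gives 1-diazo-3-ethoxybut-3-en-2-one F6 as the Wolff precursor. Irradiation of F6 with 3 at 300–350 nm in ClCH2CH2Cl at room temperature, followed by warming to 80 °C to finish the electrocyclic cascade through 6, 7 and 8, should give 9, where the route is rejoined.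

3. Step 8. C-acylation of the hindered triether may be slow, 17 may be trifluoroacetylated instead, or acid may shift benzyl groups. The fallback replaces the electrophilic acylation by nucleophilic aryl addition and oxidation. It sets out from 15 and 17. Bromination of 17 with NBS in MeCN at 0 °C gives 2-bromo-1,3,5-tris(benzyloxy)benzene F7 as the only monobromide. Br/Li exchange on F7 with n-BuLi in THF at −78 °C gives [2,4,6-tris(benzyloxy)phenyl]lithium F8 in solution. Premixed with anhydrous CeCl3 to suppress enolisation, F8 should add to the aldehyde of 15 in preference to the chromone at −78 °C and give rac-5-ethoxy-8-{2-hydroxy-2-[2,4,6-tris(benzyloxy)phenyl]ethyl}-7-(triisopropylsilyloxy)-4H-chromen-4-one F9 as the secondary alcohol. Dess–Martin oxidation of F9 gives 19, where the route is rejoined.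

Further compounds
F1 | step 11 | 8-{2-[2,4-bis(benzyloxy)-6-hydroxyphenyl]-2-oxoethyl}-5-ethoxy-7-(triisopropylsilyloxy)-4H-chromen-4-one | O=C(Cc1c(O[Si](C(C)C)(C(C)C)C(C)C)cc(OCC)c2c(=O)ccoc12)c1c(O)cc(OCc2ccccc2)cc1OCc1ccccc1
F2 | step 11 | rac-(2R,3S)-5,7-bis(benzyloxy)-2-[3,4-bis(benzyloxy)phenyl]-3-[5-ethoxy-4-oxo-7-(triisopropylsilyloxy)-4H-chromen-8-yl]chroman-4-one | O=c1ccoc2c1c(OCC)cc(O[Si](C(C)C)(C(C)C)C(C)C)c2[C@@H]1C(=O)c2c(OCc3ccccc3)cc(OCc3ccccc3)cc2O[C@H]1c1ccc(OCc2ccccc2)c(OCc2ccccc2)c1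
F3 | step 11 | (2S,3R)-5,7-bis(benzyloxy)-2-[3,4-bis(benzyloxy)phenyl]-3-{(2S)-2-[4-(benzyloxy)phenyl]-5-ethoxy-4-oxo-7-(triisopropylsilyloxy)chroman-8-yl}chroman-4-one | O=C1C[C@@H](c2ccc(OCc3ccccc3)cc2)Oc2c1c(OCC)cc(O[Si](C(C)C)(C(C)C)C(C)C)c2[C@H]1C(=O)c2c(OCc3ccccc3)cc(OCc3ccccc3)cc2O[C@@H]1c1ccc(OCc2ccccc2)c(OCc2ccccc2)c1
F4 | step 2 | 3-ethoxybut-3-en-2-one | CCOC(=C)C(C)=O
F5 | step 2 | 5-ethoxy-1,1,1-trifluorohex-5-ene-2,4-dione | CCOC(=C)C(=O)CC(=O)C(F)(F)F
F6 | step 2 | 1-diazo-3-ethoxybut-3-en-2-one | CCOC(=C)C(=O)C=[N+]=[N-]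
F7 | step 8 | 2-bromo-1,3,5-tris(benzyloxy)benzene | Brc1c(OCc2ccccc2)cc(OCc2ccccc2)cc1OCc1ccccc1
F8 | step 8 | [2,4,6-tris(benzyloxy)phenyl]lithium | [Li]c1c(OCc2ccccc2)cc(OCc2ccccc2)cc1OCc1ccccc1
F9 | step 8 | rac-5-ethoxy-8-{2-hydroxy-2-[2,4,6-tris(benzyloxy)phenyl]ethyl}-7-(triisopropylsilyloxy)-4H-chromen-4-one | OC(Cc1c(O[Si](C(C)C)(C(C)C)C(C)C)cc(OCC)c2c(=O)ccoc12)c1c(OCc2ccccc2)cc(OCc2ccccc2)cc1OCc1ccccc1
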